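**Strategy**

Everything rests on closing the cyclopentenone (C8–C12, prostanoid numbering) at the C9–C10 bond, ketone carbon to chlorinated vinyl carbon, by rhodium-catalysed trans-hydroacylation of a chloroalkyne. The step exploits the hidden symmetry of carbinol carbon C12: its two methylene neighbours, ring C8 and side-chain C13, both stem from CH2CHO arms of an achiral dialdehyde, 3-(chloroethynyl)-3-silyloxypentanedial, made by ozonolysis of a cyclopentene. A chiral catalyst engages one enantiotopic formyl group, so a single operation builds the ring, the 2-chloroenone and the only stereocentre, and leaves the second aldehyde for the Z-octenyl chain. An aldol condensation then attaches the dienoate chain.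

Key step: step 3

Remark on the chemistry: the sense of induction of the chiral ligand in step 3 cannot be predicted; a first screen would settle the choice of enantiomer.

Positions are named by prostanoid numbering: C9 ketone carbon, C10 chlorinated carbon, C11 ring CH=, C12 carbinol carbon, C8 ring carbon bearing the exocyclic alkene, C13 side-chain CH2.

**Route**

Step 1
Reactants: 1 cyclopent-3-en-1-one; 2 (Z)-1,2-dichloroethene
Product: 5 1-(chloroethynyl)cyclopent-3-en-1-yl triethylsilyl ether, via lithium chloroacetylide 3 (not isolated), via lithium alkoxide 4 (not isolated)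
Conditions: 2 (slight excess), MeLi (2 equiv per 2), Et2O, 0 °C; then 1, −78 °C; then Et3SiOTf, −78 → 0 °C
Reagents that add atoms: triethylsilyl trifluoromethanesulfonate, CC[Si](CC)(CC)OS(=O)(=O)C(F)(F)F
Why: Acetylide 1,2-addition to a ketone with in-situ O-silylation: lithium chloroacetylide, formed from the cis-dichloroalkene by lithiation, anti elimination of LiCl and a second lithiation, is nucleophilic but only weakly basic, so it should add to the enolisable ketone at −78 °C, and the tertiary alkoxide is trapped by the silyl triflate; the product has a mirror plane, so no stereocentre arises.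

Step 2
Reactants: 5 1-(chloroethynyl)cyclopent-3-en-1-yl triethylsilyl ether
Product: 7 3-(chloroethynyl)-3-[(triethylsilyl)oxy]pentanedial, via secondary ozonide 6 (not isolated)
Conditions: O3, CH2Cl2, −78 °C, stopped at the first blue colour; then Me2S, −78 °C → rt; chromatography
Reagents that add atoms: ozone, O=[O+][O-]
Why: Alkene ozonolysis with reductive work-up: ozone attacks the electron-rich cis-disubstituted ring alkene far faster than the electron-poor chloroalkyne, and dimethyl sulfide reduces the ozonide to the dialdehyde, which is still achiral (two enantiotopic CH2CHO arms on the carbinol carbon).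

Step 3
Reactants: 7 3-(chloroethynyl)-3-[(triethylsilyl)oxy]pentanedial
Product: 8 (4S)-2-chloro-4-(2-oxoethyl)-4-[(triethylsilyl)oxy]cyclopent-2-en-1-one
Conditions: [Rh(cod)(iPr-DuPHOS)]BF4 (10 mol %; ligand enantiomer chosen to deliver (4S)-8; iPr-DuPHOS = 1,2-bis(2,5-diisopropylphospholan-1-yl)benzene), pre-hydrogenated in acetone to remove cod, then Ar; 7, acetone, rt
Reagents that add atoms: none
Why: Proposed new method: oxidative addition of one formyl C–H bond to the cationic bisphosphine complex of monovalent rhodium gives an acyl hydride of trivalent rhodium, net trans addition of Rh–H across the tethered chloroalkyne (hydrogen to the inner carbon) gives a six-membered rhodacycle, and C–C reductive elimination joins the acyl carbon to the chlorine-bearing carbon. The closest known reaction type is the rhodium-catalysed cyclisation of 4-alkynals to cyclopent-2-enones, which is also known in enantioselective form as kinetic resolution of 3-substituted 4-alkynals and as desymmetrisation of 3,3-dialkynyl aldehydes; new here are the 1-chloroalkyne and the choice between two enantiotopic formyl groups instead of two alkynes. The five-membered ring closes in a formal 5-endo-dig mode, made possible because the bond is formed by reductive elimination from the metallacycle and not by direct attack on the alkyne. The new stereocentre at the silyloxy carbon is controlled by the C2-symmetric ligand, which reads the difference between the silyloxy group and the spectator CH2CHO arm in the diastereomeric alkyne-insertion transition states, in the way it reads the 3-substituents in the known resolutions, and reversible C–H addition lets both arms funnel through the faster one. Regioselectivity is secured by the tether (the exo mode would give a cyclobutanone, which small-bite-angle ligands disfavour), and a second hydroacylation of the remaining aldehyde is not expected because it would require insertion of the trisubstituted chloroenone alkene to give a strained bicycle. The C(sp)–Cl bond, the strongest carbon–halogen bond among haloalkynes, should survive the catalyst at room temperature, and the quaternary carbon favours cyclisation by the Thorpe–Ingold effect.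

Step 4
Reactants: 8 (4S)-2-chloro-4-(2-oxoethyl)-4-[(triethylsilyl)oxy]cyclopent-2-en-1-one; 9 hexyltriphenylphosphonium bromide
Product: 11 (4S)-2-chloro-4-[(2Z)-oct-2-en-1-yl]-4-[(triethylsilyl)oxy]cyclopent-2-en-1-one, via hexylidenetriphenylphosphorane 10 (not isolated)
Conditions: 9, NaN(SiMe3)2 (slight deficit relative to 9), THF, 0 °C; then 8, −78 → −40 °C
Reagents that add atoms: none
Why: Wittig olefination with a non-stabilised ylide under lithium-free conditions, which gives the Z-alkene by kinetic formation of the cis-oxaphosphetane; the aldehyde should react at −78 °C much faster than the conjugated, hindered ketone, the slight deficit of base limits enolisation, and the stereocentre is not touched.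

Step 5
Reactants: 12 (4-carboxybutyl)triphenylphosphonium bromide; 13 [(tert-butyldimethylsilyl)oxy]acetaldehyde
Product: 15 (5Z)-7-[(tert-butyldimethylsilyl)oxy]hept-5-enoic acid, via ylide carboxylate 14 (not isolated)
Conditions: 12, NaN(SiMe3)2 (2 equiv), THF, 0 °C; then 13, −78 °C → rt; work-up at pH 4
Reagents that add atoms: none
Why: Z-selective Wittig olefination of an α-silyloxy aldehyde with the non-stabilised carboxylate ylide under lithium-free conditions (kinetic cis-oxaphosphetane), the free carboxylate keeping the ylide from cyclising as an ester would.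

Step 6
Reactants: 15 (5Z)-7-[(tert-butyldimethylsilyl)oxy]hept-5-enoic acid
Product: 17 methyl (5Z)-7-hydroxyhept-5-enoate, via (5Z)-7-hydroxyhept-5-enoic acid 16 (not isolated)
Conditions: HCl (catalytic, 1.25 M in MeOH), MeOH, 0 °C → rt
Reagents that add atoms: methanol, CO
Why: Acid-catalysed methanolysis removes the primary silyl ether and Fischer esterification then converts the acid into the methyl ester in the same solution, while the isolated Z-alkene and the primary allylic alcohol should tolerate dilute methanolic HCl at room temperature.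

Step 7
Reactants: 17 methyl (5Z)-7-hydroxyhept-5-enoate
Product: 18 methyl (5Z)-7-oxohept-5-enoate
Conditions: Dess–Martin periodinane, NaHCO3, CH2Cl2, 0 °C; used at once
Reagents that add atoms: none
Why: Dess–Martin oxidation of a primary allylic alcohol under bicarbonate buffer at 0 °C stops at the aldehyde and is mild enough not to isomerise the Z-enal, which is used without storage.

Step 8
Reactants: 11 (4S)-2-chloro-4-[(2Z)-oct-2-en-1-yl]-4-[(triethylsilyl)oxy]cyclopent-2-en-1-one; 18 methyl (5Z)-7-oxohept-5-enoate
Product: 20 methyl (5Z,14Z)-10-chloro-7-hydroxy-9-oxo-12-[(triethylsilyl)oxy]prosta-5,10,14-trien-1-oate (C12 as in 11; mixture at C7 and C8), via lithium dienolate 19 (not isolated)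
Conditions: LiN(iPr)2 (1.05 equiv), THF, −78 °C; then 18, −78 °C; AcOH quench at −78 °C
Reagents that add atoms: none
Why: Directed aldol addition: the lithium amide removes a proton from the only enolisable position (the ring CH2) to give the cross-conjugated lithium dienolate, which cannot expel the β-silyloxy group because that would create a cyclopentadienone, and which should add 1,2 to the enal at −78 °C; the two new centres form as a mixture that the next step erases.

Step 9
Reactants: 20 methyl (5Z,14Z)-10-chloro-7-hydroxy-9-oxo-12-[(triethylsilyl)oxy]prosta-5,10,14-trien-1-oate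
Product: 22 methyl (5Z,7E,12R,14Z)-10-chloro-9-oxo-12-[(triethylsilyl)oxy]prosta-5,7,10,14-tetraen-1-oate, via allylic mesylate 21 (not isolated)
Conditions: MsCl, Et3N, CH2Cl2, −20 → 0 °C; chromatography
Reagents that add atoms: none
Why: Mesylation of the secondary allylic alcohol followed by E1cB elimination of the β-mesyloxy ketone under the same conditions gives the cross-conjugated dienone, the 7E isomer (side chain anti to the ring carbonyl) being expected as the main product and separable from any 7Z isomer by chromatography, while the low temperature disfavours ionisation of the allylic mesylate that would scramble the 5Z alkene.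

Step 10
Reactants: 22 methyl (5Z,7E,12R,14Z)-10-chloro-9-oxo-12-[(triethylsilyl)oxy]prosta-5,7,10,14-tetraen-1-oate
Product: 23 chlorovulone I
Conditions: HF·pyridine, pyridine, THF, 0 °C
Reagents that add atoms: none
Why: Fluoride-mediated cleavage of the tertiary triethylsilyl ether with pyridine-buffered HF should leave the dienone, the methyl ester and the three alkenes untouched, and the tertiary carbinol does not ionise because its cation, conjugated to the electron-poor dienone, is strongly destabilised.

**Compound list**

1 | cyclopent-3-en-1-one | O=C1CC=CC1 | starting material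
2 | (Z)-1,2-dichloroethene | Cl/C=C\Cl | starting material
3 | lithium chloroacetylide | [Li]C#CCl | intermediate
4 | lithium 1-(chloroethynyl)cyclopent-3-en-1-olate | [Li]OC1(C#CCl)CC=CC1 | intermediate
5 | 1-(chloroethynyl)cyclopent-3-en-1-yl triethylsilyl ether | CC[Si](CC)(CC)OC1(C#CCl)CC=CC1 | intermediate
6 | 3-(chloroethynyl)-3-[(triethylsilyl)oxy]-6,7,8-trioxabicyclo[3.2.1]octane (secondary ozonide, diastereomer mixture) | ClC#CC1(O[Si](CC)(CC)CC)CC2OOC(C1)O2 | intermediate
7 | 3-(chloroethynyl)-3-[(triethylsilyl)oxy]pentanedial | O=CCC(C#CCl)(O[Si](CC)(CC)CC)CC=O | intermediate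
8 | (4S)-2-chloro-4-(2-oxoethyl)-4-[(triethylsilyl)oxy]cyclopent-2-en-1-one | O=CC[C@@]1(O[Si](CC)(CC)CC)C=C(Cl)C(=O)C1 | intermediate
9 | hexyltriphenylphosphonium bromide | CCCCCC[P+](c1ccccc1)(c1ccccc1)c1ccccc1.[Br-] | starting material
10 | hexylidenetriphenylphosphorane | CCCCCC=P(c1ccccc1)(c1ccccc1)c1ccccc1 | intermediate
11 | (4S)-2-chloro-4-[(2Z)-oct-2-en-1-yl]-4-[(triethylsilyl)oxy]cyclopent-2-en-1-one | CCCCC/C=C\C[C@@]1(O[Si](CC)(CC)CC)C=C(Cl)C(=O)C1 | intermediate
12 | (4-carboxybutyl)triphenylphosphonium bromide | OC(=O)CCCC[P+](c1ccccc1)(c1ccccc1)c1ccccc1.[Br-] | starting material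
13 | [(tert-butyldimethylsilyl)oxy]acetaldehyde | CC(C)(C)[Si](C)(C)OCC=O | starting material
14 | sodium 5-(triphenylphosphoranylidene)pentanoate | [Na+].[O-]C(=O)CCCC=P(c1ccccc1)(c1ccccc1)c1ccccc1 | intermediate
15 | (5Z)-7-[(tert-butyldimethylsilyl)oxy]hept-5-enoic acid | CC(C)(C)[Si](C)(C)OC/C=C\CCCC(=O)O | intermediate
16 | (5Z)-7-hydroxyhept-5-enoic acid | OC/C=C\CCCC(=O)O | intermediate
17 | methyl (5Z)-7-hydroxyhept-5-enoate | OC/C=C\CCCC(=O)OC | intermediate
18 | methyl (5Z)-7-oxohept-5-enoate | O=C/C=C\CCCC(=O)OC | intermediate
19 | lithium dienolate of 11 (O–Li on C9, double bonds C8=C9 and C10=C11) | CCCCC/C=C\C[C@@]1(O[Si](CC)(CC)CC)C=C(Cl)C(O[Li])=C1 | intermediate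
20 | methyl (5Z,14Z)-10-chloro-7-hydroxy-9-oxo-12-[(triethylsilyl)oxy]prosta-5,10,14-trien-1-oate (C12 as in 11; mixture at C7 and C8) | CCCCC/C=C\C[C@@]1(O[Si](CC)(CC)CC)C=C(Cl)C(=O)C1C(O)/C=C\CCCC(=O)OC | intermediate
21 | 7-methanesulfonate of 20 | CCCCC/C=C\C[C@@]1(O[Si](CC)(CC)CC)C=C(Cl)C(=O)C1C(OS(C)(=O)=O)/C=C\CCCC(=O)OC | intermediate
22 | methyl (5Z,7E,12R,14Z)-10-chloro-9-oxo-12-[(triethylsilyl)oxy]prosta-5,7,10,14-tetraen-1-oate | CCCCC/C=C\C[C@@]1(O[Si](CC)(CC)CC)C=C(Cl)C(=O)/C1=C/C=C\CCCC(=O)OC | intermediate
23 | chlorovulone I, methyl (5Z,7E,12R,14Z)-10-chloro-12-hydroxy-9-oxoprosta-5,7,10,14-tetraen-1-oate | CCCCC/C=C\C[C@@]1(O)C=C(Cl)C(=O)/C1=C/C=C\CCCC(=O)OC | target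

**Count**

Total steps: 10. Longest linear sequence: 7 (steps 1, 2, 3, 4, 8, 9, 10).

**Steps most likely to fail**

First, step 3 (proposed new method). What may go wrong:
- insertion of the cationic rhodium into the C(sp)–Cl bond, or a 1,2-chloride shift to a chlorovinylidene, in place of alkyne hydroacylation;
- decarbonylation of the acyl rhodium hydride;
- weak discrimination between the two enantiotopic formyl arms.

The fallback uses known chemistry only: the stereocentre comes from the chiral pool and the chlorine is put on the finished enone. It carries over none of compounds 1–7: it sets out from purchased (4R)-4-[(tert-butyldimethylsilyl)oxy]cyclopent-2-en-1-one F1 and returns to the route at compound 8. Allylmagnesium bromide (THF, −78 °C) adds 1,2 to the ketone anti to the silyloxy group to give allyl carbinol F2. Bu4NF gives diol F3. MnO2 oxidises only the secondary allylic alcohol to hydroxy enone F4, so the purchased stereocentre is spent after it has set the carbinol centre. Et3SiCl, imidazole and DMAP in DMF give silyl ether F5. Nucleophilic epoxidation of the enone (t-BuOOH, DBU) gives epoxy ketone F6. Chloride opening at the α-carbon (MgCl2 in MeCN, or dry HCl at low temperature) gives chlorohydrin F7, which loses water to allyl chloroenone F8. Ozonolysis of the terminal alkene of F8 (O3, then Me2S), which is far more reactive than the chloroenone alkene, gives 8.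

Second, step 9. What may go wrong: loss of geometric control in the E1cB elimination (the 7Z isomer forms in quantity), and scrambling of the 5Z alkene through ionisation or SN2′ substitution of the allylic mesylate.

The fallback builds the two alkenes in separate operations. It sets out from compound 11 and returns at compound 22. The lithium dienolate 19 of 11 is added to dry 2,2-dimethoxyacetaldehyde to give aldol adduct F9. Its mesylate F10 (MsCl, Et3N) has no allylic leaving group and eliminates to (7E)-enone acetal F11. Mild hydrolysis (LiBF4, wet MeCN) gives enal F12; at this stage the 7-alkene can be equilibrated toward E without risk to a 5Z alkene, which does not exist yet. Z-selective Wittig reaction of F12 with ylide carboxylate 14 (from 12 and NaN(SiMe3)2, THF, −78 °C) gives acid F13. MeI and KHCO3 in DMF give 22.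

Third, step 4. What may go wrong: enolisation of the chloroenone or β-elimination of the silyloxy group by the basic alkylidene ylide, and erosion of Z selectivity.

The fallback forms the Z-alkene with a less basic ylide and attaches the pentyl group by cross-coupling. It sets out from compound 8 and returns at compound 11. Stork–Zhao olefination of 8 ((iodomethyl)triphenylphosphonium iodide, NaN(SiMe3)2, THF/DMPU, −78 °C) gives (Z)-vinyl iodide F14. Negishi coupling with n-pentylzinc bromide (PdCl2(dppf), THF, rt) proceeds with retention of alkene geometry and gives 11.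

**Further compounds**

F1 | step 3 | (4R)-4-[(tert-butyldimethylsilyl)oxy]cyclopent-2-en-1-one (purchased) | O=C1C=C[C@H](O[Si](C)(C)C(C)(C)C)C1
F2 | step 3 | (1S,4R)-4-[(tert-butyldimethylsilyl)oxy]-1-(prop-2-en-1-yl)cyclopent-2-en-1-ol | C=CC[C@@]1(O)C=C[C@H](O[Si](C)(C)C(C)(C)C)C1
F3 | step 3 | (1S,4R)-1-(prop-2-en-1-yl)cyclopent-2-ene-1,4-diol | C=CC[C@@]1(O)C=C[C@H](O)C1
F4 | step 3 | (4S)-4-hydroxy-4-(prop-2-en-1-yl)cyclopent-2-en-1-one | C=CC[C@@]1(O)C=CC(=O)C1
F5 | step 3 | (4S)-4-(prop-2-en-1-yl)-4-[(triethylsilyl)oxy]cyclopent-2-en-1-one | C=CC[C@@]1(O[Si](CC)(CC)CC)C=CC(=O)C1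
F6 | step 3 | (4S)-2,3-epoxy-4-(prop-2-en-1-yl)-4-[(triethylsilyl)oxy]cyclopentan-1-one (epoxide face not specified) | C=CC[C@@]1(O[Si](CC)(CC)CC)C2OC2C(=O)C1
F7 | step 3 | (4S)-2-chloro-3-hydroxy-4-(prop-2-en-1-yl)-4-[(triethylsilyl)oxy]cyclopentan-1-one (C2 and C3 not specified) | C=CC[C@@]1(O[Si](CC)(CC)CC)C(O)C(Cl)C(=O)C1
F8 | step 3 | (4S)-2-chloro-4-(prop-2-en-1-yl)-4-[(triethylsilyl)oxy]cyclopent-2-en-1-one | C=CC[C@@]1(O[Si](CC)(CC)CC)C=C(Cl)C(=O)C1
F9 | step 9 | 2-chloro-5-(1-hydroxy-2,2-dimethoxyethyl)-4-[(2Z)-oct-2-en-1-yl]-4-[(triethylsilyl)oxy]cyclopent-2-en-1-one (silyloxy carbon as in 11; mixture at the two new centres) | CCCCC/C=C\C[C@@]1(O[Si](CC)(CC)CC)C=C(Cl)C(=O)C1C(O)C(OC)OC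
F10 | step 9 | methanesulfonate of F9 | CCCCC/C=C\C[C@@]1(O[Si](CC)(CC)CC)C=C(Cl)C(=O)C1C(OS(C)(=O)=O)C(OC)OC
F11 | step 9 | (5E)-2-chloro-5-(2,2-dimethoxyethylidene)-4-[(2Z)-oct-2-en-1-yl]-4-[(triethylsilyl)oxy]cyclopent-2-en-1-one (silyloxy carbon as in 11) | CCCCC/C=C\C[C@@]1(O[Si](CC)(CC)CC)C=C(Cl)C(=O)/C1=C/C(OC)OC
F12 | step 9 | (2E)-2-{3-chloro-5-[(2Z)-oct-2-en-1-yl]-2-oxo-5-[(triethylsilyl)oxy]cyclopent-3-en-1-ylidene}acetaldehyde (silyloxy carbon as in 11) | CCCCC/C=C\C[C@@]1(O[Si](CC)(CC)CC)C=C(Cl)C(=O)/C1=C/C=O
F13 | step 9 | (5Z,7E,12R,14Z)-10-chloro-9-oxo-12-[(triethylsilyl)oxy]prosta-5,7,10,14-tetraen-1-oic acid | CCCCC/C=C\C[C@@]1(O[Si](CC)(CC)CC)C=C(Cl)C(=O)/C1=C/C=C\CCCC(=O)O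
F14 | step 4 | (4S)-2-chloro-4-[(2Z)-3-iodoprop-2-en-1-yl]-4-[(triethylsilyl)oxy]cyclopent-2-en-1-one | I/C=C\C[C@@]1(O[Si](CC)(CC)CC)C=C(Cl)C(=O)C1
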